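**Direct plan and its weak points**

A direct plan would make the two arenes separately and join them last.
Ring B would be grown from a silyl-protected chain enone by malonate Michael–Claisen annulation, decarboxylation to the cyclohexane-1,3-dione A1 and dehydrogenation, then benzylated and desilylated to the alcohol A2.
The ring A acid A3 would come from a bought bromobenzaldehyde (demethylation, benzylation, B-alkyl Suzuki coupling, oxidation); acylation of A2 by activated A3 would give the tribenzyl ester A4, and hydrogenolysis the target.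
Weakest would be (a) the Pd/C dehydrogenation of A1 near 165 °C, which is prone to disproportionation and silyl ether loss and would end five steps spent on a ring that can be bought as a 5-haloresorcinol;
(b) the acylation of the secondary alcohol A2 by the 2,6-disubstituted benzoyl derivative of A3, the most hindered bond of the molecule made last from the two most valuable fragments, neither affordable in excess;
(c) the protecting-group traffic (silyl on and off, demethylation then benzylation, two benzylations, one hydrogenolysis, an aldehyde-to-acid oxidation), close to half of all steps with no skeletal bond formed.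
The annulation would also leave its two ring stereocentres to chance, harmless only because aromatisation erases them.

**Plan of the new route**

The retrosynthesis first cuts the ring B aryl–CH2 bond (made as an aryl–alkyne bond from bought 5-iodoresorcinol, then hydrogenated), then cuts ring A itself across C1–C2 and C5–C6 into an alk-2-ynoate and a 1,1,3-trioxygenated butadiene, and last the ester C–O bond, now that of an unhindered alkynoic acid.
Ring A (C1 carboxyl-bearing, C2 OH, C3, C4 OMe, C5, C6 chain-bearing) arises from an acyclic diyne ester that already holds both (R) carbinols and the finished ester; ring B is never built and enters last.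
The feature used: C1 and C6 are adjacent and carry the carboxyl group and the chain, which are the two sp carbons of an ynoate, while C2–C5 with oxygen at C2 and C4 are the four carbons of an acetoacetate-derived vinylketene acetal.
The carboxyl oxidation level at C2 makes the ring aromatic by loss of methanol without an oxidant and delivers C2–OH and C4–OMe already differentiated.
Both stereocentres come from (R)-2-propyloxirane by acetylide opening and alkyne zipper; no dehydrogenation, no acylation by a hindered benzoyl derivative and no protecting-group step occur (the acetate is part of the target).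

Key step: step 9

Remark: 5-iodobenzene-1,3-diol (19) is taken as a purchasable compound; the vinylketene acetal 15 is drawn as its (1E) isomer, and its geometry has no bearing on the product.

**Chain of the alcohol part**

Step 1
Reactants: 1 (R)-2-propyloxirane [(R)-1,2-epoxypentane]; 2 hex-1-yne
Product: 4 (R)-undec-6-yn-4-ol, via hex-1-ynyllithium 3 (not isolated)
Conditions: 2 (1.3 equiv), n-BuLi, THF, −78 °C; BF3·OEt2; then 1, −78 °C; aq. NH4Cl
Reagents that add atoms: none
Why: Yamaguchi–Hirao alkynylation, in which the alkynyl borate formed from 3 and BF3·OEt2 opens the activated epoxide by SN2 attack at the unsubstituted CH2, so no bond to the stereocentre is touched and C4 keeps the (R) configuration of 1 (the new CH2C≡C branch outranks propyl just as the ring CH2O did).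

Step 2
Reactants: 4 (R)-undec-6-yn-4-ol
Product: 5 (R)-undec-10-yn-4-ol
Conditions: KH, H2N(CH2)3NH2, 0 °C to rt (KNH(CH2)3NH2 formed in situ); then H2O
Reagents that add atoms: none
Why: Alkyne zipper reaction, in which repeated propargyl/allenyl deprotonation and reprotonation walk the triple bond along the chain away from the alkoxide-bearing carbon until the irreversibly formed terminal acetylide drains the equilibrium, while the carbinol C–H of the alkoxide is not acidic and C4 should stay (R).

**Chain of the acid part**

Step 3
Reactants: 1 (R)-2-propyloxirane; 6 non-1-yne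
Product: 8 (R)-tetradec-6-yn-4-ol, via non-1-ynyllithium 7 (not isolated)
Conditions: 6 (1.3 equiv), n-BuLi, THF, −78 °C; BF3·OEt2; then 1, −78 °C; aq. NH4Cl
Reagents that add atoms: none
Why: The same Yamaguchi–Hirao SN2 opening at the epoxide CH2 as in step 1, now with the nine-carbon acetylide, leaves the stereocentre untouched and (R).

Step 4
Reactants: 8 (R)-tetradec-6-yn-4-ol
Product: 9 (R)-tetradec-13-yn-4-ol
Conditions: KH, H2N(CH2)3NH2, 0 °C to rt (KNH(CH2)3NH2 formed in situ); then H2O
Reagents that add atoms: none
Why: Alkyne zipper reaction as in step 2, which should move the triple bond over seven positions to the chain end with the (R) carbinol carried along as its inert alkoxide.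

Step 5
Reactants: 9 (R)-tetradec-13-yn-4-ol
Product: 11 (R)-12-hydroxypentadec-2-ynoic acid, via dilithiated alkynol 10 (not isolated)
Conditions: n-BuLi (2.2 equiv), THF, −78 to 0 °C; CO2 (g), −78 °C to rt; 1 M HCl
Reagents that add atoms: carbon dioxide, O=C=O
Why: Carboxylation of a lithium acetylide, in which the sp carbanion of 10 adds to CO2 while the alkyl carbonate formed at the alkoxide oxygen loses CO2 again on acidification, so that only the C1 carboxyl group is gained and the carbinol is untouched.

Step 6
Reactants: 11 (R)-12-hydroxypentadec-2-ynoic acid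
Product: 12 (R)-12-acetoxypentadec-2-ynoic acid
Conditions: Ac2O, pyridine, DMAP (cat.), CH2Cl2, 0 °C to rt; then H2O, rt; dilute HCl wash
Reagents that add atoms: acetic anhydride, CC(=O)OC(C)=O
Why: DMAP-catalysed O-acetylation reacts at the O–H bond only, so the acetate of the target is installed with retention, and any acyl transfer to the carboxyl group is reversed by the aqueous stir.

**Ester, ring A, ring B**

Step 7
Reactants: 12 (R)-12-acetoxypentadec-2-ynoic acid; 5 (R)-undec-10-yn-4-ol
Product: 13 (R)-undec-10-yn-4-yl (R)-12-acetoxypentadec-2-ynoate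
Conditions: DCC, DMAP (5 mol%), CH2Cl2, 0 °C to rt
Reagents that add atoms: none
Why: Steglich esterification, in which the activated carboxyl group of the linear, unhindered alk-2-ynoic acid acylates the secondary alcohol at oxygen, so the carbinol C–O bond is not broken and its (R) configuration is retained, while the acetate and the terminal alkyne are inert.

Step 8
Reactants: 14 methyl (E)-3-methoxybut-2-enoate
Product: 15 1,3-dimethoxy-1-(trimethylsilyloxy)buta-1,3-diene (Brassard's diene)
Conditions: LiN(i-Pr)2, THF, −78 °C; TMSCl, −78 °C to rt; distillation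
Reagents that add atoms: chlorotrimethylsilane, C[Si](C)(C)Cl
Why: γ-Deprotonation of the vinylogous carbonate ester gives the cross-conjugated dienolate, which is trapped on oxygen by the chlorosilane (silyl ketene acetal formation) to give the 1,1,3-trioxygenated diene.

Step 9
Reactants: 13 (R)-undec-10-yn-4-yl (R)-12-acetoxypentadec-2-ynoate; 15 1,3-dimethoxy-1-(trimethylsilyloxy)buta-1,3-diene
Product: 18 (R)-undec-10-yn-4-yl 2-[(R)-9-acetoxydodecyl]-6-hydroxy-4-methoxybenzoate, via cyclohexa-1,4-diene cycloadduct 16 (not isolated), via aryl trimethylsilyl ether 17 (not isolated)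
Conditions: 15 (4 equiv, in portions), toluene, 120 °C, sealed tube; then 0.5 M HCl, THF, rt
Reagents that add atoms: none
Why: Normal-electron-demand [4+2] cycloaddition of the electron-rich vinylketene acetal 15 to the only electron-poor alkyne of 13 gives the cyclohexa-1,4-diene 16, whose mixed ketal carbon and doubly allylic CH2 lose methanol by 1,4-elimination to the aryl silyl ether 17, which the acid work-up cleaves to the hydrogen-bonded phenol 18. The closest known reaction type is the aromatising Diels–Alder reaction of 1,1,3-trioxygenated buta-1,3-dienes with acetylenic esters, which is also known for alk-2-ynoate esters of secondary alcohols with 1,3-bis(silyloxy)dienes as a way to build a resorcylate ring on a finished ester. Ring A closes in an intermolecular 4π + 2π mode that forms C1–C2 and C5–C6 in one operation, so no ring-size or Baldwin question arises. The only new stereocentre is the ketal carbon of 16, which needs no control because it becomes an sp2 carbon in 17, and the two carbinols are remote from every bond that is made or broken and stay (R). The step needs regioselectivity, chemoselectivity and the right leaving group: the largest HOMO coefficient of 15 lies on its unsubstituted CH2 terminus and the largest LUMO coefficient of the ynoate on its chain-bearing β-carbon, so the ketene acetal carbon ends up at C2 next to the ester and the methoxy carbon at C4; the terminal alkyne is not a dienophile for an electron-rich diene; and any adduct that does not lose methanol thermally is led by acid hydrolysis of its silyl ketal through the dienone tautomer to the same phenol.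

Step 10
Reactants: 18 (R)-undec-10-yn-4-yl 2-[(R)-9-acetoxydodecyl]-6-hydroxy-4-methoxybenzoate; 19 5-iodobenzene-1,3-diol
Product: 20 (R)-11-(3,5-dihydroxyphenyl)undec-10-yn-4-yl 2-[(R)-9-acetoxydodecyl]-6-hydroxy-4-methoxybenzoate
Conditions: PdCl2(PPh3)2 (3 mol%), CuI (5 mol%), Et3N, THF, rt, degassed
Reagents that add atoms: none
Why: Sonogashira coupling, in which oxidative addition of the aryl iodide to zerovalent palladium and transmetalation from the copper acetylide of the only terminal alkyne should give the aryl alkyne at room temperature, the three phenols (meta to iodine, unable to cyclise onto the alkyne), the acetate and the benzoate being spectators under Et3N.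

Step 11
Reactants: 20 (R)-11-(3,5-dihydroxyphenyl)undec-10-yn-4-yl 2-[(R)-9-acetoxydodecyl]-6-hydroxy-4-methoxybenzoate
Product: 21 5'-methoxy-integracin A, (R)-11-(3,5-dihydroxyphenyl)undecan-4-yl 2-[(R)-9-acetoxydodecyl]-6-hydroxy-4-methoxybenzoate
Conditions: H2 (1 atm), 10% Pd/C, EtOAc, rt
Reagents that add atoms: none
Why: Heterogeneous catalytic hydrogenation saturates the aryl alkyne to the CH2CH2 link, while the benzoate of a non-benzylic alcohol, the acetate, the methyl ether and the phenols offer no hydrogenolysable bond, so both carbinols stay (R).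

**Compound list**

1 | (R)-2-propyloxirane | CCC[C@@H]1CO1 | starting material
2 | hex-1-yne | C#CCCCC | starting material
3 | hex-1-ynyllithium | [Li]C#CCCCC | intermediate
4 | (R)-undec-6-yn-4-ol | CCC[C@@H](O)CC#CCCCC | intermediate
5 | (R)-undec-10-yn-4-ol | CCC[C@@H](O)CCCCCC#C | intermediate
6 | non-1-yne | C#CCCCCCCC | starting material
7 | non-1-ynyllithium | [Li]C#CCCCCCCC | intermediate
8 | (R)-tetradec-6-yn-4-ol | CCC[C@@H](O)CC#CCCCCCCC | intermediate
9 | (R)-tetradec-13-yn-4-ol | CCC[C@@H](O)CCCCCCCCC#C | intermediate
10 | dilithiated (R)-tetradec-13-yn-4-ol (lithium alkoxide at O4, lithium acetylide at C14) | CCC[C@@H](O[Li])CCCCCCCCC#C[Li] | intermediate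
11 | (R)-12-hydroxypentadec-2-ynoic acid | CCC[C@@H](O)CCCCCCCCC#CC(=O)O | intermediate
12 | (R)-12-acetoxypentadec-2-ynoic acid | CCC[C@@H](OC(C)=O)CCCCCCCCC#CC(=O)O | intermediate
13 | (R)-undec-10-yn-4-yl (R)-12-acetoxypentadec-2-ynoate | CCC[C@@H](OC(C)=O)CCCCCCCCC#CC(=O)O[C@H](CCC)CCCCCC#C | intermediate
14 | methyl (E)-3-methoxybut-2-enoate | CO/C(C)=C/C(=O)OC | starting material
15 | (1E)-1,3-dimethoxy-1-(trimethylsilyloxy)buta-1,3-diene (Brassard's diene) | CO/C(O[Si](C)(C)C)=C\C(OC)=C | intermediate
16 | (R)-undec-10-yn-4-yl 2-[(R)-9-acetoxydodecyl]-4,6-dimethoxy-6-(trimethylsilyloxy)cyclohexa-1,4-diene-1-carboxylate (ketal carbon uncontrolled) | CCC[C@@H](OC(C)=O)CCCCCCCCC1=C(C(=O)O[C@H](CCC)CCCCCC#C)C(OC)(O[Si](C)(C)C)C=C(OC)C1 | intermediate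
17 | (R)-undec-10-yn-4-yl 2-[(R)-9-acetoxydodecyl]-4-methoxy-6-(trimethylsilyloxy)benzoate | CCC[C@@H](OC(C)=O)CCCCCCCCc1cc(OC)cc(O[Si](C)(C)C)c1C(=O)O[C@H](CCC)CCCCCC#C | intermediate
18 | (R)-undec-10-yn-4-yl 2-[(R)-9-acetoxydodecyl]-6-hydroxy-4-methoxybenzoate | CCC[C@@H](OC(C)=O)CCCCCCCCc1cc(OC)cc(O)c1C(=O)O[C@H](CCC)CCCCCC#C | intermediate
19 | 5-iodobenzene-1,3-diol (5-iodoresorcinol) | Oc1cc(O)cc(I)c1 | starting material
20 | (R)-11-(3,5-dihydroxyphenyl)undec-10-yn-4-yl 2-[(R)-9-acetoxydodecyl]-6-hydroxy-4-methoxybenzoate | CCC[C@@H](OC(C)=O)CCCCCCCCc1cc(OC)cc(O)c1C(=O)O[C@H](CCC)CCCCCC#Cc1cc(O)cc(O)c1 | intermediate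
21 | 5'-methoxy-integracin A, (R)-11-(3,5-dihydroxyphenyl)undecan-4-yl 2-[(R)-9-acetoxydodecyl]-6-hydroxy-4-methoxybenzoate | CCC[C@H](CCCCCCCCc1cc(OC)cc(O)c1C(=O)O[C@H](CCC)CCCCCCCc1cc(O)cc(O)c1)OC(C)=O | target

**Count and risks**

Total: 11 steps. Longest linear sequence: 8 steps (steps 3, 4, 5, 6, 7, 9, 10, 11).

Steps most likely to fail:

1. Step 9 (cycloaddition and aromatisation). The cycloaddition to a β-alkyl ynoate may be slower than thermal silyl migration and oligomerisation of the acyclic diene, or silanol instead of methanol may be lost on aromatisation, which would leave an oxygen pattern that cannot be corrected. Fallback, setting out from 13 and returning at 18: the ring would be made by a cycloaddition–cycloreversion and the methyl ether installed afterwards. Dimedone would be silylated (TMSCl, Et3N) to 5,5-dimethyl-3-(trimethylsilyloxy)cyclohex-2-en-1-one F1 and then (LiN(i-Pr)2, TMSCl, THF, −78 °C) to the s-cis-locked 5,5-dimethyl-1,3-bis(trimethylsilyloxy)cyclohexa-1,3-diene F2. Heating 13 with F2 neat at 140 °C should give the bicyclo[2.2.2]octa-2,5-diene adduct F3, which would extrude 2-methylpropene in the same pot to (R)-undec-10-yn-4-yl 2-[(R)-9-acetoxydodecyl]-4,6-bis(trimethylsilyloxy)benzoate F4. Dilute HCl in THF would then give the resorcylate (R)-undec-10-yn-4-yl 2-[(R)-9-acetoxydodecyl]-4,6-dihydroxybenzoate F5. Methylation with MeI (1.05 equiv) and K2CO3 in acetone at rt should take place only at the 4-hydroxyl, since the 6-hydroxyl is hydrogen-bonded to the ester carbonyl, and would give 18.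

2. Step 10 (Sonogashira coupling with three free phenols). Oxidative homocoupling of the valuable terminal alkyne and slow turnover with a partly deprotonated, copper-binding iodoresorcinol may compete. Fallback, setting out from 18 and arriving at 21: semi-hydrogenation (H2, Pd/CaCO3 poisoned with Pb(OAc)2, quinoline, EtOAc) would give the terminal alkene (R)-undec-10-en-4-yl 2-[(R)-9-acetoxydodecyl]-6-hydroxy-4-methoxybenzoate F6. Anti-Markovnikov hydroboration with 9-BBN (excess, THF, 0 °C to rt) should give (R)-11-(9-borabicyclo[3.3.1]nonan-9-yl)undecan-4-yl 2-[(R)-9-acetoxydodecyl]-6-hydroxy-4-methoxybenzoate F7. A B-alkyl Suzuki–Miyaura coupling of F7 with 19 (PdCl2(dppf), aq. K3PO4, DMF, 50 °C) would form the aryl–CH2 bond directly and give 21, so that steps 10 and 11 are both replaced.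

3. Step 4 (alkyne zipper over seven positions; step 2 is of the same kind). Migration may stop short and leave internal alkyne and allene isomers that are hard to separate, or configuration may erode if the transient propargylic alkoxide is deprotonated at the carbinol carbon. Fallback, setting out from 1 and returning at 9: the Grignard reagent (7-chloroheptyl)magnesium bromide F8, made from 1-bromo-7-chloroheptane and Mg in THF, would open 1 at its CH2 group under CuI catalysis (−30 to 0 °C) to give (R)-12-chlorododecan-4-ol F9. Displacement of chloride with LiC≡CH·H2NCH2CH2NH2 in DMSO at rt would install the terminal alkyne and give 9 without any isomerisation.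

Further compounds
F1 | step 9 | 5,5-dimethyl-3-(trimethylsilyloxy)cyclohex-2-en-1-one | CC1(C)CC(=O)C=C(O[Si](C)(C)C)C1
F2 | step 9 | 5,5-dimethyl-1,3-bis(trimethylsilyloxy)cyclohexa-1,3-diene | CC1(C)CC(O[Si](C)(C)C)=CC(O[Si](C)(C)C)=C1
F3 | step 9 | (R)-undec-10-yn-4-yl 3-[(R)-9-acetoxydodecyl]-8,8-dimethyl-1,5-bis(trimethylsilyloxy)bicyclo[2.2.2]octa-2,5-diene-2-carboxylate (bridgeheads uncontrolled) | CCC[C@@H](OC(C)=O)CCCCCCCCC1=C(C(=O)O[C@H](CCC)CCCCCC#C)C2(O[Si](C)(C)C)C=C(O[Si](C)(C)C)C1C(C)(C)C2
F4 | step 9 | (R)-undec-10-yn-4-yl 2-[(R)-9-acetoxydodecyl]-4,6-bis(trimethylsilyloxy)benzoate | CCC[C@@H](OC(C)=O)CCCCCCCCc1cc(O[Si](C)(C)C)cc(O[Si](C)(C)C)c1C(=O)O[C@H](CCC)CCCCCC#C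
F5 | step 9 | (R)-undec-10-yn-4-yl 2-[(R)-9-acetoxydodecyl]-4,6-dihydroxybenzoate | CCC[C@@H](OC(C)=O)CCCCCCCCc1cc(O)cc(O)c1C(=O)O[C@H](CCC)CCCCCC#C
F6 | step 10 | (R)-undec-10-en-4-yl 2-[(R)-9-acetoxydodecyl]-6-hydroxy-4-methoxybenzoate | CCC[C@@H](OC(C)=O)CCCCCCCCc1cc(OC)cc(O)c1C(=O)O[C@H](CCC)CCCCCC=C
F7 | step 10 | (R)-11-(9-borabicyclo[3.3.1]nonan-9-yl)undecan-4-yl 2-[(R)-9-acetoxydodecyl]-6-hydroxy-4-methoxybenzoate | CCC[C@@H](OC(C)=O)CCCCCCCCc1cc(OC)cc(O)c1C(=O)O[C@H](CCC)CCCCCCCB1C2CCCC1CCC2
F8 | step 4 | (7-chloroheptyl)magnesium bromide | ClCCCCCCC[Mg]Br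
F9 | step 4 | (R)-12-chlorododecan-4-ol | CCC[C@@H](O)CCCCCCCCCl
A1 | direct plan | 5-[(R)-8-(tert-butyldimethylsilyloxy)undecyl]cyclohexane-1,3-dione | O=C1CC(=O)CC(CCCCCCC[C@@H](CCC)O[Si](C)(C)C(C)(C)C)C1
A2 | direct plan | (R)-11-[3,5-bis(benzyloxy)phenyl]undecan-4-ol | c1ccccc1COc1cc(OCc2ccccc2)cc(CCCCCCC[C@@H](CCC)O)c1
A3 | direct plan | 2-[(R)-9-acetoxydodecyl]-6-(benzyloxy)-4-methoxybenzoic acid | CCC[C@H](CCCCCCCCc1cc(OC)cc(OCc2ccccc2)c1C(=O)O)OC(C)=O
A4 | direct plan | (R)-11-[3,5-bis(benzyloxy)phenyl]undecan-4-yl 2-[(R)-9-acetoxydodecyl]-6-(benzyloxy)-4-methoxybenzoate | CCC[C@H](CCCCCCCCc1cc(OC)cc(OCc2ccccc2)c1C(=O)O[C@H](CCC)CCCCCCCc1cc(OCc2ccccc2)cc(OCc2ccccc2)c1)OC(C)=O
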